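**Your question.** Per minute was the unit I reached for when you asked for a quick number on zeta and eta. You suspected the capture agent would steer them. But Sunday's and Monday's runs, at 0.50 mM and 2 mM, read 73.2% and 74.7% substrate at 12.0 min, a gap close to the scatter of 1 percentage point, so I set that suspicion aside for the substrate.

common to all: substrate 0.020 M (fed, over 4.0 min)
- Sunday's: partner 2 equiv; capture agent 0.50 mM; run made earlier; the fed solution adds 0.25 times the starting volume
- Monday's: partner 2 equiv; capture agent 2 mM; run made earlier; the fed solution adds 0.25 times the starting volume
- zeta: partner 2.00 equiv; capture agent 1.00 mM; the fed solution adds 0.25 times the starting volume; time 20 min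
- eta: partner 2.00 equiv; capture agent 1.00 mM; the fed solution adds 0.25 times the starting volume; time 40 min

| run | time / min | open intermediate / % | substrate / % | target / % | trapped intermediate / % |
|---|---|---|---|---|---|
| Sunday's | 1.00 | 1.2 | 24.8 | 0 | 0 |
| Sunday's | 1.33 | 1.0 | 32.7 | 0 | 0 |
| Sunday's | 2.00 | 2.6 | 47.0 | 0 | 2.9 |
| Sunday's | 3.00 | 1.8 | 73.8 | 0.6 | 0 |
| Sunday's | 5.00 | 7.5 | 91.9 | 0.8 | 2.5 |
| Sunday's | 8.00 | 14.3 | 84.7 | 0.6 | 2.1 |
| Sunday's | 12.0 | 24.3 | 73.2 | 2.5 | 0 |
| Monday's | 1.50 | 1.3 | 34.4 | 0 | 0 |
| Monday's | 3.00 | 3.5 | 71.2 | 0.6 | 1.4 |
| Monday's | 5.00 | 8.1 | 91.6 | 1.0 | 0 |
| Monday's | 6.00 | 9.9 | 89.1 | 1.1 | 1.0 |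
| Monday's | 8.00 | 16.5 | 83.7 | 0 | 0 |
| Monday's | 10.0 | 17.8 | 78.0 | 0 | 0.7 |
| Monday's | 12.0 | 23.4 | 74.7 | 1.8 | 0 |

(each reading ± 1 percentage point)

1. which of these there is most of at the end, counted by the substrate in it, zeta (target / open intermediate / substrate / trapped intermediate)
2. which of these there is most of at the end, counted by the substrate in it, eta (target / open intermediate / substrate / trapped intermediate)
3. the largest of these amounts at the end, in percent of the substrate charged, zeta
4. the largest of these amounts at the end, in percent of the substrate charged, eta

- charges are per starting volume, the dose included; the dosed solution carries all of it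
- the earlier runs were read with a standard deviation of 1 percentage point
- what may be going on: substrate -> open intermediate; open intermediate + second intermediate <-> target; target -> over-reaction product; 2 second intermediate -> homo product; open intermediate + capture agent -> trapped intermediate; partner -> second intermediate
- percentages count the whole charge, also what has not yet gone in

**The end state.** The readings pointed one way: substrate was passing into open intermediate. Target read 2.5% at 12.0 min on Sunday, and in zeta and eta the capture agent's charge limits trapped intermediate to 5.00% of the substrate. The question was therefore how fast substrate goes.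

**The clock.** I treated the fall from 5.00 min to 12.0 min as a first-order loss. The logarithm of the ratio of the two substrate readings, over the time between them, gave 0.0325 min⁻¹ on Sunday and 0.0291 min⁻¹ on Monday. I took their mean as the loss constant k, 0.0308 min⁻¹, a reading with that scatter. A steady feed puts the average substrate in at half the dosing time, so I started the clock at 2.00 min. That gave my crossing time t_c, the feed's midpoint plus the half-life ln(2)/k, when substrate stands at half the charge and the other forms together hold the other half: 24.5 min.

**My numbers.** Zeta, read at 20 min, comes before t_c, so I put substrate ahead at 57.4%. Eta, read at 40 min, comes after it. Substrate there came to 31.0%, and taking the limit 5.00% from the remainder left open intermediate ahead at 64.0%.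

**The forecast.** It named substrate at 58% for zeta, above my figure, and open intermediate at 63% for eta, below mine, holding that “The open intermediate therefore simply accumulates”.

**The result.** Zeta gave substrate at 59.4%, and eta gave open intermediate at 58.7%.

    substrate → open intermediate (k = 0.0290 min⁻¹)
    open intermediate + second intermediate ⇌ target (K = 11.0 M⁻¹, k = 1.80 M⁻¹ min⁻¹)
    target → over-reaction product (k = 8.60 × 10⁻⁵ min⁻¹)
    2 second intermediate → homo product (k = 2.20 M⁻¹ min⁻¹)
    open intermediate + capture agent → trapped intermediate (k = 4.00 M⁻¹ min⁻¹)
    partner → second intermediate (k = 0.0850 min⁻¹)

**Why they part.** Zeta and eta differ in reading time, and that difference is the main reason for the 26 points gap in substrate, 59.4% in zeta against 33.2% in eta. The crossing time 24.5 min lies between their two readings. The same flask as zeta read at 30 min, past t_c, reckoned 42.2% substrate by my constant and stood at 44.4%, with open intermediate ahead at 48.5%.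

The numbers in the tables were computed with constants of no real substance; noise was put on by code.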